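The route rests on disconnecting C8–C9 of the ten-membered carbocycle. In step 10 a γ-siloxyallylchromium made from the C9 enal adds through C9 to the C8 aldehyde: one operation closes the ten-membered ring, sets the anti C8/C9 diol with the two oxygens differentiated (O9 silylated, O8 free) and places the alkene at C1=C10. The step exploits the anti C8,C9-diol lying allylic to C1=C10 in the ten-membered ring. Its precursor is an open-chain dialdehyde: a trans C6/C7 γ-lactone carrying the saturated C8 aldehyde on C7 and, through the E-C4=C5 chain on C6, an (E)-2-(silyloxymethyl) enal (C9, C10, C14).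

Key step: step 10

Remark on the chemistry: locants are germacrane numbers (ring C1–C10, lactone C11–C13, C14 on C10, C15 on C4); the C14 oxygen is carried as a TBS ether so that it is unmasked together with O9, and the C1=C10 geometry of 15 is assumed not to matter because C1 becomes tetrahedral in the allylchromium.

**Step 1**
Reactants: 1 (4S)-4-benzyl-1,3-oxazolidin-2-one; 2 methyl 4-chloro-4-oxobutanoate
Product: 3 methyl 4-[(4S)-4-benzyl-2-oxo-1,3-oxazolidin-3-yl]-4-oxobutanoate
Conditions: n-BuLi, THF, −78 °C; then 2, −78 → 0 °C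
Reagents that add atoms: none
Why: N-acylation of the lithiated oxazolidinone by the acid chloride is the standard entry to chiral imides and leaves the methyl ester untouched at low temperature.

**Step 2**
Reactants: 4 2-methylidenepropane-1,3-diol
Product: 5 2-({[tert-butyl(dimethyl)silyl]oxy}methyl)prop-2-en-1-ol
Conditions: NaH (1.0 equiv), THF, 0 °C → rt; TBSCl (1.0 equiv)
Reagents that add atoms: tert-butyl(chloro)dimethylsilane, CC(C)(C)[Si](C)(C)Cl
Why: Silyl protection through the sparingly soluble monosodium alkoxide of a symmetrical diol should stop at the mono-ether.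

**Step 3**
Reactants: 5 2-({[tert-butyl(dimethyl)silyl]oxy}methyl)prop-2-en-1-ol
Product: 6 2-({[tert-butyl(dimethyl)silyl]oxy}methyl)prop-2-enal
Conditions: MnO2, CH2Cl2, rt
Reagents that add atoms: none
Why: Allylic alcohol oxidation with MnO2 stops at the aldehyde and gives the 2-substituted acrolein, which is used fresh.

**Step 4**
Reactants: 7 hex-1-en-5-yne
Product: 9 (2E)-3-methylhepta-2,6-dien-1-ol, via alkenylalane 8 (not isolated)
Conditions: Me3Al, Cp2ZrCl2 (0.25 equiv), CH2Cl2, 0 °C → rt; then n-BuLi, THF, −78 °C; (CH2O)n, −78 °C → rt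
Reagents that add atoms: trimethylaluminium, C[Al](C)C; formaldehyde (from paraformaldehyde), C=O
Why: Negishi zirconium-catalysed carboalumination adds methyl and aluminium syn across the terminal alkyne much faster than across the remote alkene, and the alanate is hydroxymethylated with retention, so the trisubstituted alkene is E.

**Step 5**
Reactants: 9 (2E)-3-methylhepta-2,6-dien-1-ol
Product: 10 (2E)-3-methylhepta-2,6-dienal
Conditions: MnO2, CH2Cl2, rt
Reagents that add atoms: none
Why: MnO2 allylic oxidation gives the enal under neutral conditions without E/Z isomerisation.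

**Step 6**
Reactants: 3 methyl 4-[(4S)-4-benzyl-2-oxo-1,3-oxazolidin-3-yl]-4-oxobutanoate; 10 (2E)-3-methylhepta-2,6-dienal
Product: 12 trans-lactone imide (4S)-4-benzyl-3-({(2R,3S)-2-[(1E)-2-methylhexa-1,5-dien-1-yl]-5-oxooxolan-3-yl}carbonyl)-1,3-oxazolidin-2-one, via aldol hydroxy ester 11 (not isolated)
Conditions: 3, Bu2BOTf, i-Pr2NEt, CH2Cl2, −78 → 0 °C; 10, −78 → 0 °C; H2O2, pH 7 buffer, MeOH, 0 °C; then PPTS (cat.), CH2Cl2, rt
Reagents that add atoms: none
Why: In this Evans syn aldol the Z boron enolate of the imide (formed at the imide α-carbon, not at the ester) adds through a closed chair transition state on the face away from the benzyl group, which sets C6 and C7, and the C6 hydroxyl then closes onto the methyl ester, the syn adduct giving the trans γ-lactone.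

**Step 7**
Reactants: 12 trans-lactone imide
Product: 13 (4R,5R)-4-(hydroxymethyl)-5-[(1E)-2-methylhexa-1,5-dien-1-yl]oxolan-2-one
Conditions: NaBH4, THF/H2O (4:1), 0 °C → rt; NH4Cl quench
Reagents that add atoms: none
Why: Reductive removal of the auxiliary works because the exocyclic imide carbonyl is far more electrophilic towards borohydride than the γ-lactone, so C8 is taken to the primary alcohol and the oxazolidinone is released.

**Step 8**
Reactants: 13 (4R,5R)-4-(hydroxymethyl)-5-[(1E)-2-methylhexa-1,5-dien-1-yl]oxolan-2-one; 6 2-({[tert-butyl(dimethyl)silyl]oxy}methyl)prop-2-enal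
Product: 14 (2E,6E)-2-({[tert-butyl(dimethyl)silyl]oxy}methyl)-7-[(2R,3R)-3-(hydroxymethyl)-5-oxooxolan-2-yl]-6-methylhepta-2,6-dienal
Conditions: 6 (4 equiv), second-generation Hoveyda–Grubbs catalyst RuCl2(H2IMes)(=CH-C6H4-2-O-i-Pr) (10 mol %), CH2Cl2, 40 °C
Reagents that add atoms: none
Why: Olefin cross-metathesis between the unhindered terminal alkene and a 2-substituted acrolein, which does not homodimerise, should give the trisubstituted (E)-enal while the trisubstituted C4=C5 alkene stays inert.

**Step 9**
Reactants: 14 hydroxy enal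
Product: 15 trans-lactone dialdehyde (2R,3S)-2-[(1E,5E)-6-formyl-7-{[tert-butyl(dimethyl)silyl]oxy}-2-methylhepta-1,5-dien-1-yl]-5-oxooxolane-3-carbaldehyde
Conditions: Dess–Martin periodinane, NaHCO3, CH2Cl2, 0 °C → rt; used crude
Reagents that add atoms: none
Why: Dess–Martin oxidation forms the C8 aldehyde under buffered, non-basic conditions, which avoids β-elimination of the lactone carboxylate and epimerisation at C7.

**Step 10**
Reactants: 15 trans-lactone dialdehyde
Product: 17 ten-membered lactone with free 8-OH, 9-OSiEt3 and 14-OTBS (trans C6/C7 lactone, anti C8/C9, E C4=C5, in-ring cis C1=C10), via γ-siloxyallylchromium 16 (not isolated)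
Conditions: CrCl2 (6 equiv), Et3SiCl (3 equiv), THF (10 % DMF), rt, slow addition of 15 to 0.003 M; then H2O
Reagents that add atoms: chlorotriethylsilane, CC[Si](Cl)(CC)CC
Why: Proposed new method: two equivalents of divalent chromium reduce the conjugated C9 aldehyde (CrCl2 does not reduce the saturated C8 aldehyde), Et3SiCl traps the oxygen, and the γ-siloxyallylchromium 16 (metal on C1, E-siloxyalkene from the s-trans enal) adds through C9 to the C8 carbonyl in a six-membered chair transition state with allyl transposition; the closest known reaction is the intermolecular CrCl2/R3SiCl cross-pinacol-type coupling of enals with aldehydes, here made intramolecular. The ten-membered ring closes by a 10-exo-trig carbonyl addition that forms C8–C9 and returns the alkene to C1=C10. C9 is set relative to C8 by the chair (E-siloxyalkene, substituents equatorial, hence the anti diol), and C8 by Felkin–Anh attack with the C7–C6 bond anti to the incoming carbon. Chemoselectivity between the two aldehydes rests on the conjugation of the C9 aldehyde, and ring closure over oligomerisation on slow addition at high dilution. The required in-ring cis C1=C10 geometry should follow from C2 taking the axial site on C1 to avoid A(1,2) strain with the C14 substituent, and from the lower strain of the cis cycloalkene in the forming ring. Silicon stays on O9 and O8 is released as the free hydroxyl on work-up, so the two oxygens are differentiated for the later esters.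

**Step 11**
Reactants: 17 ten-membered hydroxy lactone
Product: 18 8-O-trimethylsilyl ether of 17
Conditions: TMSCl, imidazole, CH2Cl2, 0 °C
Reagents that add atoms: chlorotrimethylsilane, C[Si](C)(C)Cl
Why: Silyl protection of the C8 hydroxyl ensures that no C8 alkoxide, which could trigger 1,2-silyl migration from O9 or translactonisation, is present in the enolate step.

**Step 12**
Reactants: 18 8-O-trimethylsilyl ether
Product: 20 C11 dimethylaminomethyl lactone with free 8-OH (Mannich base; C11 configuration immaterial), via TMS-protected Mannich base 19 (not isolated)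
Conditions: LiN(i-Pr)2, THF, −78 °C; CH2=NMe2+ I−, −78 → 0 °C; then citric acid, MeOH, 0 °C
Reagents that add atoms: N,N-dimethylmethyleneiminium iodide, C=[N+](C)C.[I-]
Why: Mannich alkylation of the lactone lithium enolate with the preformed iminium salt introduces C13 at C11, and mild acid methanolysis then removes only the labile trimethylsilyl ether.

**Step 13**
Reactants: 20 Mannich base
Product: 22 α-methylidene lactone with free 8-OH, 9-OSiEt3 and 14-OTBS, via quaternary ammonium iodide 21 (not isolated)
Conditions: MeI, MeOH, rt; then NaHCO3, CH2Cl2/H2O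
Reagents that add atoms: none
Why: N-methylation followed by base-induced β-elimination of trimethylamine (Hofmann-type) unveils the C11=C13 methylidene.

**Step 14**
Reactants: 22 α-methylidene hydroxy lactone
Product: 23 8-O-methacrylate of 22
Conditions: methacrylic anhydride, Et3N, DMAP (cat.), CH2Cl2, 0 °C → rt
Reagents that add atoms: methacrylic anhydride, C=C(C)C(=O)OC(=O)C(C)=C
Why: DMAP-catalysed acyl transfer esterifies the only free hydroxyl, at C8.

**Step 15**
Reactants: 23 8-O-methacrylate
Product: 24 9,14-diol 8-methacrylate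
Conditions: HF·pyridine, pyridine, THF, 0 °C → rt
Reagents that add atoms: none
Why: Fluoride-mediated desilylation removes the secondary triethylsilyl and the primary TBS ether in one operation without touching the esters or acrylate units.

**Step 16**
Reactants: 24 9,14-diol
Product: 25 9-hydroxy C14 enal
Conditions: TEMPO (cat.), PhI(OAc)2, CH2Cl2, rt
Reagents that add atoms: none
Why: Oxoammonium (TEMPO) oxidation is strongly selective for the primary allylic C14 alcohol over the hindered secondary C9 alcohol and stops at the enal.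

**Step 17**
Reactants: 25 9-hydroxy C14 enal
Product: 26 9-acetoxy C14 enal
Conditions: Ac2O, pyridine, DMAP (cat.), CH2Cl2, 0 °C
Reagents that add atoms: acetic anhydride, CC(=O)OC(C)=O
Why: DMAP-catalysed acetylation caps the C9 hydroxyl promptly, before the neighbouring methacrylate can migrate.

**Step 18**
Reactants: 26 9-acetoxy C14 enal
Product: 27 C14 carboxylic acid
Conditions: NaClO2, NaH2PO4, 2-methylbut-2-ene, t-BuOH/H2O, 0 °C → rt
Reagents that add atoms: sodium chlorite, [Na+].[O-]Cl=O
Why: Pinnick oxidation converts the enal into the acid, and the scavenger protects the C4=C5 alkene from hypochlorous acid.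

**Step 19**
Reactants: 27 C14 carboxylic acid
Product: 28 C14 methyl ester (4,5-alkene)
Conditions: MeI, KHCO3, DMF, rt
Reagents that add atoms: iodomethane, CI
Why: O-alkylation of the carboxylate under weakly basic conditions forms the methyl ester without a nucleophile that could add to the methylidene lactone or the methacrylate.

**Step 20**
Reactants: 28 C14 methyl ester
Product: 29 target, (4R,5R,6S,7R,8R,9S)-9-acetoxy-4,5-epoxy-8-methacryloyloxy C14 methyl ester 12,6-lactone
Conditions: m-CPBA, NaHCO3, CH2Cl2, 0 °C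
Reagents that add atoms: 3-chloroperoxybenzoic acid, OOC(=O)c1cccc(Cl)c1
Why: In this Prilezhaev epoxidation the peracid reacts only with the electron-rich C4=C5 (the other three alkenes are conjugated to carbonyls) and should approach the peripheral face, which in the conformer with H6 eclipsing C15 is the face carrying O6, giving the 4R,5R trans-epoxide.

**Compound list**
1 | (4S)-4-benzyl-1,3-oxazolidin-2-one | O=C1N[C@@H](Cc2ccccc2)CO1 | starting material
2 | methyl 4-chloro-4-oxobutanoate | COC(=O)CCC(Cl)=O | starting material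
3 | methyl 4-[(4S)-4-benzyl-2-oxo-1,3-oxazolidin-3-yl]-4-oxobutanoate | COC(=O)CCC(=O)N1[C@@H](Cc2ccccc2)COC1=O | intermediate
4 | 2-methylidenepropane-1,3-diol | C=C(CO)CO | starting material
5 | 2-({[tert-butyl(dimethyl)silyl]oxy}methyl)prop-2-en-1-ol | C=C(CO)CO[Si](C)(C)C(C)(C)C | intermediate
6 | 2-({[tert-butyl(dimethyl)silyl]oxy}methyl)prop-2-enal | C=C(C=O)CO[Si](C)(C)C(C)(C)C | intermediate
7 | hex-1-en-5-yne | C#CCCC=C | starting material
8 | dimethyl[(1E)-2-methylhexa-1,5-dien-1-yl]alumane | C[Al](C)/C=C(\C)CCC=C | intermediate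
9 | (2E)-3-methylhepta-2,6-dien-1-ol | OC/C=C(\C)CCC=C | intermediate
10 | (2E)-3-methylhepta-2,6-dienal | O=C/C=C(\C)CCC=C | intermediate
11 | methyl (3S,4R,5E)-3-{[(4S)-4-benzyl-2-oxo-1,3-oxazolidin-3-yl]carbonyl}-4-hydroxy-6-methyldeca-5,9-dienoate | COC(=O)C[C@H](C(=O)N1[C@@H](Cc2ccccc2)COC1=O)[C@H](O)/C=C(\C)CCC=C | intermediate
12 | (4S)-4-benzyl-3-({(2R,3S)-2-[(1E)-2-methylhexa-1,5-dien-1-yl]-5-oxooxolan-3-yl}carbonyl)-1,3-oxazolidin-2-one (trans-lactone) | O=C(N1[C@@H](Cc2ccccc2)COC1=O)[C@H]3CC(=O)O[C@@H]3/C=C(\C)CCC=C | intermediate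
13 | (4R,5R)-4-(hydroxymethyl)-5-[(1E)-2-methylhexa-1,5-dien-1-yl]oxolan-2-one (trans-lactone) | OC[C@H]1CC(=O)O[C@@H]1/C=C(\C)CCC=C | intermediate
14 | (2E,6E)-2-({[tert-butyl(dimethyl)silyl]oxy}methyl)-7-[(2R,3R)-3-(hydroxymethyl)-5-oxooxolan-2-yl]-6-methylhepta-2,6-dienal | OC[C@H]1CC(=O)O[C@@H]1/C=C(\C)CC/C=C(\CO[Si](C)(C)C(C)(C)C)C=O | intermediate
15 | (2R,3S)-2-[(1E,5E)-6-formyl-7-{[tert-butyl(dimethyl)silyl]oxy}-2-methylhepta-1,5-dien-1-yl]-5-oxooxolane-3-carbaldehyde (trans-lactone dialdehyde) | O=C[C@H]1CC(=O)O[C@@H]1/C=C(\C)CC/C=C(\CO[Si](C)(C)C(C)(C)C)C=O | intermediate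
16 | γ-siloxyallylchromium: dichlorochromium (trivalent chromium) on C1, (E)-triethylsilyl enol ether at C9=C10, C8 aldehyde intact | O=C[C@H]1CC(=O)O[C@@H]1/C=C(\C)CCC([Cr](Cl)Cl)/C(CO[Si](C)(C)C(C)(C)C)=C/O[Si](CC)(CC)CC | intermediate
17 | 14-(tert-butyldimethylsilyloxy)-8-hydroxy-9-(triethylsilyloxy)germacra-1(10),4-dien-12,6-olide; trans C6/C7 lactone, anti C8/C9, E C4=C5, in-ring cis C1=C10 | O[C@@H]1[C@H]2CC(=O)O[C@@H]2/C=C(\C)CC/C=C(/CO[Si](C)(C)C(C)(C)C)[C@@H]1O[Si](CC)(CC)CC | intermediate
18 | 8-O-trimethylsilyl ether of 17 | C[Si](C)(C)O[C@@H]1[C@H]2CC(=O)O[C@@H]2/C=C(\C)CC/C=C(/CO[Si](C)(C)C(C)(C)C)[C@@H]1O[Si](CC)(CC)CC | intermediate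
19 | 11-(dimethylaminomethyl) derivative of 18 (C11 not defined) | C[Si](C)(C)O[C@@H]1[C@H]2C(CN(C)C)C(=O)O[C@@H]2/C=C(\C)CC/C=C(/CO[Si](C)(C)C(C)(C)C)[C@@H]1O[Si](CC)(CC)CC | intermediate
20 | 11-(dimethylaminomethyl) derivative of 17 (Mannich base, C11 not defined) | O[C@@H]1[C@H]2C(CN(C)C)C(=O)O[C@@H]2/C=C(\C)CC/C=C(/CO[Si](C)(C)C(C)(C)C)[C@@H]1O[Si](CC)(CC)CC | intermediate
21 | N-methyl quaternary ammonium iodide of 20 | O[C@@H]1[C@H]2C(C[N+](C)(C)C)C(=O)O[C@@H]2/C=C(\C)CC/C=C(/CO[Si](C)(C)C(C)(C)C)[C@@H]1O[Si](CC)(CC)CC.[I-] | intermediate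
22 | 14-(tert-butyldimethylsilyloxy)-8-hydroxy-9-(triethylsilyloxy)germacra-1(10),4,11(13)-trien-12,6-olide | O[C@@H]1[C@H]2C(=C)C(=O)O[C@@H]2/C=C(\C)CC/C=C(/CO[Si](C)(C)C(C)(C)C)[C@@H]1O[Si](CC)(CC)CC | intermediate
23 | 8-O-methacrylate of 22 | C=C(C)C(=O)O[C@@H]1[C@H]2C(=C)C(=O)O[C@@H]2/C=C(\C)CC/C=C(/CO[Si](C)(C)C(C)(C)C)[C@@H]1O[Si](CC)(CC)CC | intermediate
24 | 9,14-dihydroxy-8-methacryloyloxygermacra-1(10),4,11(13)-trien-12,6-olide | C=C(C)C(=O)O[C@@H]1[C@H]2C(=C)C(=O)O[C@@H]2/C=C(\C)CC/C=C(/CO)[C@@H]1O | intermediate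
25 | 9-hydroxy-8-methacryloyloxy-14-oxogermacra-1(10),4,11(13)-trien-12,6-olide | C=C(C)C(=O)O[C@@H]1[C@H]2C(=C)C(=O)O[C@@H]2/C=C(\C)CC/C=C(/C=O)[C@@H]1O | intermediate
26 | 9-acetoxy-8-methacryloyloxy-14-oxogermacra-1(10),4,11(13)-trien-12,6-olide | C=C(C)C(=O)O[C@@H]1[C@H]2C(=C)C(=O)O[C@@H]2/C=C(\C)CC/C=C(/C=O)[C@@H]1OC(C)=O | intermediate
27 | 9-acetoxy-8-methacryloyloxy-12,6-olide C14 carboxylic acid | C=C(C)C(=O)O[C@@H]1[C@H]2C(=C)C(=O)O[C@@H]2/C=C(\C)CC/C=C(/C(=O)O)[C@@H]1OC(C)=O | intermediate
28 | methyl ester of 27 (4,5-alkene) | C=C(C)C(=O)O[C@@H]1[C@H]2C(=C)C(=O)O[C@@H]2/C=C(\C)CC/C=C(/C(=O)OC)[C@@H]1OC(C)=O | intermediate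
29 | CNP0153978.4: (4R,5R,6S,7R,8R,9S)-9-acetoxy-4,5-epoxy-8-methacryloyloxy C14 methyl ester 12,6-olide, E C1=C10 | C=C(C)C(=O)O[C@@H]1[C@H]2C(=C)C(=O)O[C@@H]2[C@H]2O[C@]2(C)CC/C=C(/C(=O)OC)[C@@H]1OC(C)=O | target

**Count**
Total steps: 20. Longest linear sequence: 17 steps (steps 4–20, from hex-1-en-5-yne 7).

**Steps most likely to fail**

1. Step 10. Intermolecular coupling or simple reduction of the enal may outrun ring closure, the allylchromium may add to the wrong face of C8, or the in-ring trans C1=C10 isomer may form. The fallback uses known chemistry, sets out from 13 and returns at 17. Alcohol 13 is oxidised with Dess–Martin periodinane/NaHCO3 to the vinyl-terminated trans-lactone aldehyde F1. F1 and enal 6 are then coupled intermolecularly with CrCl2/Et3SiCl in THF, the established intermolecular cross-pinacol-type reaction (chair transition state for anti, Felkin–Anh at C8). This gives the acyclic anti-diol 9-triethylsilyl ether F2, which carries the C1 vinyl group and a C10 methylidene. Ring-closing metathesis of F2 with RuCl2(H2IMes)(=CH-C6H4-2-O-i-Pr) in dilute toluene at 80 °C forms C1=C10 with loss of ethene; the ten-membered ring should favour the in-ring cis alkene, which is 17.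

2. Step 8. Metathesis with the electron-poor 1,1-disubstituted enal may be sluggish and incomplete while 13 homodimerises and the catalyst decays. The fallback sets out from 13 and returns at 15. Cross-metathesis of 13 with the electron-richer allylic alcohol 5 gives the C8,C9-diol with CH2OH trans to C2, F3, together with its C1=C10 geometric isomer F4. Dess–Martin oxidation of both primary hydroxyls at once converts F3 into 15 and F4 into the geometric isomer of 15, F5. Both aldehydes can be fed into step 10 because the C1=C10 geometry is erased in the allylchromium.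

3. Step 20. The peracid may attack the wrong face of C4=C5, or 3-chlorobenzoic acid may open the sensitive epoxide transannularly. The fallback sets out from 28 and returns at 29 and makes no new compound (F0). It is a catalyst-controlled dioxirane epoxidation (Shi epoxidation) with the fructose-derived ketone enantiomer that delivers oxygen to the 4R,5R face, using KHSO5 (as 2KHSO5·KHSO4·K2SO4) in NaHCO3-buffered MeCN/dimethoxymethane/H2O at 0 °C. Facial choice then comes from the catalyst and not from the ring conformation, and no carboxylic acid is generated.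

**Further compounds**
F1 | step 10 | (2R,3S)-2-[(1E)-2-methylhexa-1,5-dien-1-yl]-5-oxooxolane-3-carbaldehyde | O=C[C@H]1CC(=O)O[C@@H]1/C=C(\C)CCC=C
F2 | step 10 | acyclic anti-8,9-diol 9-triethylsilyl ether with C1 vinyl and C10 methylidene (14-OTBS) | O[C@H]([C@H]2CC(=O)O[C@@H]2/C=C(\C)CCC=C)[C@@H](O[Si](CC)(CC)CC)C(=C)CO[Si](C)(C)C(C)(C)C
F3 | step 8 | C8,C9-diol, CH2OH trans to C2 (14-OTBS) | OC[C@H]1CC(=O)O[C@@H]1/C=C(\C)CC/C=C(\CO[Si](C)(C)C(C)(C)C)CO
F4 | step 8 | C1=C10 geometric isomer of F3 | OC[C@H]1CC(=O)O[C@@H]1/C=C(\C)CC/C=C(/CO[Si](C)(C)C(C)(C)C)CO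
F5 | step 8 | C1=C10 geometric isomer of 15 | O=C[C@H]1CC(=O)O[C@@H]1/C=C(\C)CC/C=C(/CO[Si](C)(C)C(C)(C)C)C=O
F0 | step 20 | none | none
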